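**Retrosynthetic overview**
1. The target, 5,2',4'-trihydroxy-7-methoxy-3-prenylflavone, comes from a tris-MOM-protected 3-prenylflavone by acetal cleavage.
2. Ring C (the O1–C2 bond) and the C3–prenyl bond are made in one operation: a zerovalent-palladium cycloisomerisation with O-to-C prenyl transfer of a 2-(prenyloxy)aryl ynone (the proposed new step).
3. The ynone comes from addition of a ring B lithium acetylide to a ring A benzaldehyde, then oxidation.
4. The ring A aldehyde comes from 5-methoxyresorcinol (bis-MOM, directed ortho-lithiation/formylation, mono-MOM cleavage, O-prenylation); the ring B alkyne comes from 2,4-dihydroxybenzaldehyde (bis-MOM, Ohira–Bestmann).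
5. Ring order: rings A and B are bought as benzene rings; ring C is the only ring built (step 9).

Assumption: the target has no stereocentre and no stereogenic double bond, so "single enantiomer" means the achiral compound itself; the only stereocentre in the route (carbinol 18, racemic) is removed by oxidation in step 8.

**Route**

Step 1
Reactants: 1 5-methoxyresorcinol (3,5-dihydroxyanisole); 2 chloromethyl methyl ether (MOMCl)
Product: 3 1-methoxy-3,5-bis(methoxymethoxy)benzene
Conditions: NaH (2.4 equiv), MOMCl (2.4 equiv), DMF, 0 °C to rt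
Reagents that add atoms: chloromethyl methyl ether, COCCl
Why: Williamson-type O-alkylation of both sodium phenoxides of the symmetric diol with the highly reactive α-chloro ether gives the bis-MOM ether.

Step 2
Reactants: 3 1-methoxy-3,5-bis(methoxymethoxy)benzene; 4 N,N-dimethylformamide
Product: 7 4-methoxy-2,6-bis(methoxymethoxy)benzaldehyde, via aryllithium 5 (not isolated), via lithium hemiaminal alkoxide 6 (not isolated)
Conditions: n-BuLi (1.1 equiv), THF, 0 °C, 1 h; DMF (2 equiv), 0 °C to rt; H2O
Reagents that add atoms: N,N-dimethylformamide, CN(C)C=O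
Why: Directed ortho-metalation: the C–H flanked by two OMOM groups is lithiated selectively by cooperative chelation (OMOM outranks OMe as a director), and DMF formylates the aryllithium through tetrahedral adduct 6, which collapses to the aldehyde only on aqueous quench.

Step 3
Reactants: 7 4-methoxy-2,6-bis(methoxymethoxy)benzaldehyde
Product: 8 2-hydroxy-4-methoxy-6-(methoxymethoxy)benzaldehyde
Conditions: 3 M aq. HCl (cat.), THF, rt, monitored and stopped at mono-cleavage
Reagents that add atoms: none
Why: Acid-catalysed acetal hydrolysis in which the MOM ether next to the aldehyde is assisted by the carbonyl oxygen; once one phenol is free, its strong hydrogen bond to that carbonyl removes the assistance for the second MOM ether, so the reaction stops at the mono-phenol (either MOM gives the same product because 7 is symmetric).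

Step 4
Reactants: 8 2-hydroxy-4-methoxy-6-(methoxymethoxy)benzaldehyde; 9 prenyl bromide (1-bromo-3-methylbut-2-ene)
Product: 10 4-methoxy-2-(methoxymethoxy)-6-[(3-methylbut-2-en-1-yl)oxy]benzaldehyde
Conditions: K2CO3 (1.5 equiv), prenyl bromide (1.2 equiv), DMF, rt to 40 °C
Reagents that add atoms: prenyl bromide, CC(C)=CCBr
Why: Williamson ether synthesis; the potassium phenoxide of the salicylaldehyde is O-alkylated by SN2 at the primary allylic bromide.

Step 5
Reactants: 11 2,4-dihydroxybenzaldehyde; 2 chloromethyl methyl ether (MOMCl)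
Product: 12 2,4-bis(methoxymethoxy)benzaldehyde
Conditions: NaH (2.4 equiv), MOMCl (2.4 equiv), DMF, 0 °C to rt
Reagents that add atoms: chloromethyl methyl ether, COCCl
Why: Williamson-type MOM protection; full deprotonation with NaH also alkylates the hydrogen-bonded 2-hydroxyl.

Step 6
Reactants: 12 2,4-bis(methoxymethoxy)benzaldehyde; 13 dimethyl (1-diazo-2-oxopropyl)phosphonate (Ohira–Bestmann reagent)
Product: 15 1-ethynyl-2,4-bis(methoxymethoxy)benzene, via diazoalkene 14 (not isolated)
Conditions: K2CO3 (2 equiv), MeOH, rt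
Reagents that add atoms: dimethyl (1-diazo-2-oxopropyl)phosphonate, CC(=O)C(=[N+]=[N-])P(=O)(OC)OC
Why: Seyferth–Gilbert homologation in the Ohira–Bestmann form: the diazomethylphosphonate anion made by methanolysis olefinates the aldehyde, and diazoalkene 14 loses N2 with a 1,2-hydrogen shift to give the terminal alkyne under conditions that leave MOM ethers intact.

Step 7
Reactants: 15 1-ethynyl-2,4-bis(methoxymethoxy)benzene; 10 4-methoxy-2-(methoxymethoxy)-6-[(3-methylbut-2-en-1-yl)oxy]benzaldehyde
Product: 18 racemic 3-[2,4-bis(methoxymethoxy)phenyl]-1-{4-methoxy-2-(methoxymethoxy)-6-[(3-methylbut-2-en-1-yl)oxy]phenyl}prop-2-yn-1-ol, via lithium acetylide 16 (not isolated), via lithium alkoxide 17 (not isolated)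
Conditions: n-BuLi (1.05 equiv), THF, −78 °C; then 10, −78 to 0 °C; H2O; crude used directly
Reagents that add atoms: none
Why: 1,2-Addition of a lithium acetylide to a non-enolisable aldehyde; the new carbinol stereocentre forms as a racemate, which does not matter because it is oxidised in step 8.

Step 8
Reactants: 18 racemic propargylic alcohol
Product: 19 3-[2,4-bis(methoxymethoxy)phenyl]-1-{4-methoxy-2-(methoxymethoxy)-6-[(3-methylbut-2-en-1-yl)oxy]phenyl}prop-2-yn-1-one
Conditions: activated MnO2 (15 equiv), CH2Cl2, rt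
Reagents that add atoms: none
Why: MnO2 oxidation of a doubly activated (benzylic and propargylic) alcohol under neutral conditions that spare the prenyl ether, the MOM ethers and the alkyne.

Step 9
Reactants: 19 2-(prenyloxy)aryl ynone
Product: 22 2-[2,4-bis(methoxymethoxy)phenyl]-7-methoxy-5-(methoxymethoxy)-3-(3-methylbut-2-en-1-yl)-4H-chromen-4-one, via prenylpalladium phenoxide ion pair 20 (not isolated), via C3-palladated flavone 21 (not isolated)
Conditions: Pd2(dba)3 (2.5 mol%), XPhos (6 mol%), 4 Å MS, dry THF (0.05 M), 60 °C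
Reagents that add atoms: none
Why: Proposed new method: a zerovalent-palladium-catalysed cycloisomerisation with 1,3 O-to-C prenyl transfer, in which mono-ligated zerovalent palladium ionises the aryl prenyl ether (the leaving phenoxide is stabilised by the ortho ynone carbonyl) to ion pair 20, the cationic (η3-prenyl)palladium then binds the in-plane π-bond of the ynone and the tethered phenoxide adds anti in the 6-endo-dig (oxa-Michael) sense to close ring C as vinylpalladium 21, and C(sp2)–C(sp3) reductive elimination at the unhindered CH2 end of the prenyl ligand forms the C3–prenyl bond and returns zerovalent palladium (O-reprenylation is degenerate and reversible, and aprotic conditions suppress protodepalladation); the closest known reaction type is the palladium-catalysed amino- or oxypalladation/reductive elimination of o-alkynylanilides with allyl esters and of allyl o-alkynylphenyl ethers to 3-allylindoles and 3-allylbenzofurans, which to my knowledge has not been shown for an o-(allyloxy)aryl ynone, for closure of a chromone ring, or with a prenyl group.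

Step 10
Reactants: 22 tris-MOM 3-prenylflavone
Product: 23 2-(2,4-dihydroxyphenyl)-5-hydroxy-7-methoxy-3-(3-methylbut-2-en-1-yl)-4H-chromen-4-one (target)
Conditions: HCl (1.25 M in MeOH), rt to 40 °C
Reagents that add atoms: none
Why: Acid-catalysed acetal methanolysis removes all three MOM groups much faster than the trisubstituted alkene is protonated, the aryl methyl ether is inert, and the C3 prenyl group has no phenol placed for five- or six-membered ring closure (2'-OH and 5-OH would need eight-membered rings).

**Compound list**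
1 | 5-methoxyresorcinol | COc1cc(O)cc(O)c1 | starting material
2 | chloromethyl methyl ether (MOMCl) | COCCl | starting material
3 | 1-methoxy-3,5-bis(methoxymethoxy)benzene | COCOc1cc(OC)cc(OCOC)c1 | intermediate
4 | N,N-dimethylformamide | CN(C)C=O | starting material
5 | [4-methoxy-2,6-bis(methoxymethoxy)phenyl]lithium | [Li]c1c(OCOC)cc(OC)cc1OCOC | intermediate
6 | lithium (dimethylamino)[4-methoxy-2,6-bis(methoxymethoxy)phenyl]methanolate | [Li]OC(N(C)C)c1c(OCOC)cc(OC)cc1OCOC | intermediate
7 | 4-methoxy-2,6-bis(methoxymethoxy)benzaldehyde | COCOc1cc(OC)cc(OCOC)c1C=O | intermediate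
8 | 2-hydroxy-4-methoxy-6-(methoxymethoxy)benzaldehyde | COCOc1cc(OC)cc(O)c1C=O | intermediate
9 | prenyl bromide (1-bromo-3-methylbut-2-ene) | CC(C)=CCBr | starting material
10 | 4-methoxy-2-(methoxymethoxy)-6-[(3-methylbut-2-en-1-yl)oxy]benzaldehyde | COCOc1cc(OC)cc(OCC=C(C)C)c1C=O | intermediate
11 | 2,4-dihydroxybenzaldehyde | O=Cc1ccc(O)cc1O | starting material
12 | 2,4-bis(methoxymethoxy)benzaldehyde | COCOc1ccc(C=O)c(OCOC)c1 | intermediate
13 | dimethyl (1-diazo-2-oxopropyl)phosphonate | CC(=O)C(=[N+]=[N-])P(=O)(OC)OC | starting material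
14 | 1-(2-diazoethenyl)-2,4-bis(methoxymethoxy)benzene | COCOc1ccc(C=C=[N+]=[N-])c(OCOC)c1 | intermediate
15 | 1-ethynyl-2,4-bis(methoxymethoxy)benzene | COCOc1ccc(C#C)c(OCOC)c1 | intermediate
16 | {[2,4-bis(methoxymethoxy)phenyl]ethynyl}lithium | [Li]C#Cc1ccc(OCOC)cc1OCOC | intermediate
17 | lithium alkoxide of carbinol 18 (racemic) | [Li]OC(C#Cc1ccc(OCOC)cc1OCOC)c1c(OCOC)cc(OC)cc1OCC=C(C)C | intermediate
18 | racemic 3-[2,4-bis(methoxymethoxy)phenyl]-1-{4-methoxy-2-(methoxymethoxy)-6-[(3-methylbut-2-en-1-yl)oxy]phenyl}prop-2-yn-1-ol | OC(C#Cc1ccc(OCOC)cc1OCOC)c1c(OCOC)cc(OC)cc1OCC=C(C)C | intermediate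
19 | 3-[2,4-bis(methoxymethoxy)phenyl]-1-{4-methoxy-2-(methoxymethoxy)-6-[(3-methylbut-2-en-1-yl)oxy]phenyl}prop-2-yn-1-one | O=C(C#Cc1ccc(OCOC)cc1OCOC)c1c(OCOC)cc(OC)cc1OCC=C(C)C | intermediate
20 | ion pair of the ring A phenoxide of 19 and the (η3-prenyl)palladium cation (phosphine omitted, prenyl drawn in its σ-form) | [O-]c1cc(OC)cc(OCOC)c1C(=O)C#Cc1ccc(OCOC)cc1OCOC.CC(C)=CC[Pd+] | intermediate
21 | C3-palladated flavone, (flavon-3-yl)(prenyl)palladium (phosphine omitted) | COCOc1ccc(-c2oc3cc(OC)cc(OCOC)c3c(=O)c2[Pd]CC=C(C)C)c(OCOC)c1 | intermediate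
22 | 2-[2,4-bis(methoxymethoxy)phenyl]-7-methoxy-5-(methoxymethoxy)-3-(3-methylbut-2-en-1-yl)-4H-chromen-4-one | COCOc1ccc(-c2oc3cc(OC)cc(OCOC)c3c(=O)c2CC=C(C)C)c(OCOC)c1 | intermediate
23 | 2-(2,4-dihydroxyphenyl)-5-hydroxy-7-methoxy-3-(3-methylbut-2-en-1-yl)-4H-chromen-4-one | COc1cc(O)c2c(=O)c(CC=C(C)C)c(-c3ccc(O)cc3O)oc2c1 | target

**Step count and risks**

Total steps: 10. Longest linear sequence: 8 steps (1, 2, 3, 4, 7, 8, 9, 10); the ring B arm is 2 steps (5, 6).

The three steps most likely to fail:

Step 9 (proposed new step). Possible failures are 5-exo closure to an aurone, protodepalladation to the 3-unsubstituted flavone, coupling at the tertiary prenyl terminus, or no turnover. The fallback uses known chemistry only, sets out from ynone 19 and comes back at 22. Heating 19 with Pd(PPh3)4 (5 mol%) and Et2NH (5 equiv) in EtOH at 60 °C cleaves the aryl prenyl ether (Tsuji–Trost deallylation, Et2NH as prenyl acceptor) to the free phenol 1-[2-hydroxy-4-methoxy-6-(methoxymethoxy)phenyl]-3-[2,4-bis(methoxymethoxy)phenyl]prop-2-yn-1-one F1. F1 is not isolated, because the same amine mediates its 6-endo cyclisation (conjugate addition–elimination) to 2-[2,4-bis(methoxymethoxy)phenyl]-7-methoxy-5-(methoxymethoxy)-4H-chromen-4-one F2. Deprotonation of F2 at C3 with lithium diisopropylamide (THF, −78 °C) gives the 3-lithioflavone F3, which is quenched in the flask with I2 to 2-[2,4-bis(methoxymethoxy)phenyl]-3-iodo-7-methoxy-5-(methoxymethoxy)-4H-chromen-4-one F4. Stille coupling of F4 with tributyl(3-methylbut-2-en-1-yl)stannane (Pd(PPh3)4, DMF, 80 °C) joins C3 to the CH2 end of the prenyl group and gives 22, which goes on to step 10.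

Step 3 (selective mono-MOM cleavage). It may over-run to the diol or stall as a mixture. The fallback sets out from 7 and comes back at 10, desymmetrising by alkylation instead of by partial hydrolysis. Both MOM groups of 7 are removed (HCl in MeOH, rt) to give 2,6-dihydroxy-4-methoxybenzaldehyde F5. One equivalent of prenyl bromide 9 with K2CO3 in acetone at rt then gives 2-hydroxy-4-methoxy-6-[(3-methylbut-2-en-1-yl)oxy]benzaldehyde F6; the second hydroxyl is held in a hydrogen bond to the aldehyde and reacts much more slowly. MOM protection of F6 (NaH, MOMCl 2, DMF) gives 10.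

Step 7 (carbinol 18). The 2,4,6-trioxygenated benzylic and propargylic alcohol ionises easily and may not survive work-up or reach step 8 in good yield. The fallback sets out from aldehyde 10 (with alkyne 15) and comes back at 19 without passing through 18. Pinnick oxidation of 10 (NaClO2, NaH2PO4, 2-methylbut-2-ene, t-BuOH/H2O) gives 4-methoxy-2-(methoxymethoxy)-6-[(3-methylbut-2-en-1-yl)oxy]benzoic acid F7. 1-Chloro-N,N,2-trimethylprop-1-en-1-amine in CH2Cl2 converts F7 under neutral conditions into 4-methoxy-2-(methoxymethoxy)-6-[(3-methylbut-2-en-1-yl)oxy]benzoyl chloride F8. Acyl Sonogashira coupling of F8 with 15 (PdCl2(PPh3)2, CuI, Et3N, THF, rt) gives ynone 19.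

**Further compounds**
F1 | step 9 | 1-[2-hydroxy-4-methoxy-6-(methoxymethoxy)phenyl]-3-[2,4-bis(methoxymethoxy)phenyl]prop-2-yn-1-one | COCOc1cc(OC)cc(O)c1C(=O)C#Cc1ccc(OCOC)cc1OCOC
F2 | step 9 | 2-[2,4-bis(methoxymethoxy)phenyl]-7-methoxy-5-(methoxymethoxy)-4H-chromen-4-one | COCOc1ccc(-c2cc(=O)c3c(OCOC)cc(OC)cc3o2)c(OCOC)c1
F3 | step 9 | {2-[2,4-bis(methoxymethoxy)phenyl]-7-methoxy-5-(methoxymethoxy)-4-oxo-4H-chromen-3-yl}lithium | COCOc1ccc(-c2oc3cc(OC)cc(OCOC)c3c(=O)c2[Li])c(OCOC)c1
F4 | step 9 | 2-[2,4-bis(methoxymethoxy)phenyl]-3-iodo-7-methoxy-5-(methoxymethoxy)-4H-chromen-4-one | COCOc1ccc(-c2oc3cc(OC)cc(OCOC)c3c(=O)c2I)c(OCOC)c1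
F5 | step 3 | 2,6-dihydroxy-4-methoxybenzaldehyde | COc1cc(O)c(C=O)c(O)c1
F6 | step 3 | 2-hydroxy-4-methoxy-6-[(3-methylbut-2-en-1-yl)oxy]benzaldehyde | COc1cc(O)c(C=O)c(OCC=C(C)C)c1
F7 | step 7 | 4-methoxy-2-(methoxymethoxy)-6-[(3-methylbut-2-en-1-yl)oxy]benzoic acid | COCOc1cc(OC)cc(OCC=C(C)C)c1C(=O)O
F8 | step 7 | 4-methoxy-2-(methoxymethoxy)-6-[(3-methylbut-2-en-1-yl)oxy]benzoyl chloride | COCOc1cc(OC)cc(OCC=C(C)C)c1C(Cl)=O
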